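**Strategy.** Ring C of the upper chromanone is disconnected at O1–C8a and C4–C4a, so that ring A arrives as 3,5-bis(benzyloxy)benzyne. In the key step the tertiary C2 alkoxide of an open-chain β-hydroxy ester adds to the aryne, and the aryl anion so formed acylates itself on the C4 ester, which closes ring C through the C4–C4a bond. The step exploits the phloroglucinol pattern of ring A: the oxygen-bearing C8a and the acyl-bearing C4a are neighbours, and the C5 oxygen steers the carbanion onto C4a. The precursor carries perbenzylated kaempferol (through its C8) on C2 and, at C3, a hydrogenolysable twofold-symmetric hydrobenzoin ketal that sets C2 and later unveils the hemiketal.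

Key step: step 10

Remark on numbering: O1, C2, C3, C4, C4a, C5–C8, C8a refer to the upper chromanone; positions of the lower unit are written as kaempferol C8, kaempferol O7.

Assumption: the facial sense of the auxiliary-controlled addition in step 7 is taken from a chelate model and not from a measured case; the two C2 epimers are diastereomers and separable.

**Step 1**
Reactants: 1 kaempferol
Product: 2 3,5,7-tris(benzyloxy)-2-[4-(benzyloxy)phenyl]-4H-chromen-4-one
Conditions: BnBr (6 equiv), K2CO3, DMF, 80 °C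
Reagents that add atoms: benzyl bromide, BrCc1ccccc1
Why: Williamson etherification of all four hydroxyl groups, with excess halide and heat so that the hydrogen-bonded 5-OH is also alkylated; no stereocentre is involved.

**Step 2**
Reactants: 2 tetra-O-benzylkaempferol
Product: 3 3,5,7-tris(benzyloxy)-2-[4-(benzyloxy)phenyl]-8-iodo-4H-chromen-4-one
Conditions: NIS, TFA (cat.), MeCN–CH2Cl2, 0 °C → rt
Reagents that add atoms: N-iodosuccinimide, O=C1CCC(=O)N1I
Why: Electrophilic aromatic iodination of the most electron-rich ring; C8, flanked by one benzyloxy group and the ring oxygen, is less hindered than C6 between two benzyloxy groups, so mono-iodination at C8 is expected.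

**Step 3**
Reactants: 4 1-[4-(benzyloxy)phenyl]ethan-1-one
Product: 5 methyl 3-[4-(benzyloxy)phenyl]-3-oxopropanoate
Conditions: NaH, (MeO)2CO, THF, reflux; then aq. HCl
Reagents that add atoms: dimethyl carbonate, COC(=O)OC
Why: Crossed Claisen condensation (C-acylation of the ketone enolate by the carbonate), driven by deprotonation of the β-keto ester formed.

**Step 4**
Reactants: 5 β-keto ester
Product: 6 methyl 3-[4-(benzyloxy)phenyl]-2-diazo-3-oxopropanoate
Conditions: 4-acetamidobenzenesulfonyl azide, Et3N, MeCN, 0 °C → rt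
Reagents that add atoms: 4-acetamidobenzenesulfonyl azide, CC(=O)Nc1ccc(cc1)S(=O)(=O)N=[N+]=[N-]
Why: Regitz diazo transfer to the doubly activated methylene group.

**Step 5**
Reactants: 6 diazo keto ester; 7 threo-1,2-diphenylethane-1,2-diol (enantiomer chosen for the carbinol configuration of 12)
Product: 8 methyl 3-[4-(benzyloxy)phenyl]-2-[(threo-2-hydroxy-1,2-diphenylethyl)oxy]-3-oxopropanoate
Conditions: Rh2(OAc)4 (1 mol %), 7 (3 equiv), CH2Cl2, reflux
Reagents that add atoms: none
Why: Rhodium-carbenoid O–H insertion of an acceptor/acceptor diazo compound into one of the two equivalent hydroxyls of the twofold-symmetric diol (excess diol suppresses double insertion); the carbinol centres are untouched, and the new α-centre forms as an epimer mixture that becomes non-stereogenic in step 6.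

**Step 6**
Reactants: 8 hydroxy ether
Product: 10 methyl 2-[4-(benzyloxy)benzoyl]-trans-4,5-diphenyl-1,3-dioxolane-2-carboxylate, via bromo ether 9 (not isolated)
Conditions: NBS, K2CO3, MeCN, 0 °C → rt
Reagents that add atoms: none
Why: Bromination of the enol gives the tertiary α-bromo ether 9, whose bromide is displaced by the free hydroxyl (5-exo-tet, assisted by the ether oxygen), the same closure as in dioxole formation from dibromomalonates and diols; the C–O bonds at C4 and C5 are not touched, so the ring is trans, and its C2 is not stereogenic because the diol is twofold-symmetric.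

**Step 7**
Reactants: 3 8-iodo-tetra-O-benzylkaempferol; 10 ketal keto ester
Product: 12 methyl 2-[(R)-[4-(benzyloxy)phenyl](hydroxy){3,5,7-tris(benzyloxy)-2-[4-(benzyloxy)phenyl]-4-oxo-4H-chromen-8-yl}methyl]-trans-4,5-diphenyl-1,3-dioxolane-2-carboxylate, via arylmagnesium chloride 11 (not isolated)
Conditions: 3, i-PrMgCl·LiCl, THF, −40 °C; then 10, −40 → 0 °C; aq. NH4Cl
Reagents that add atoms: none
Why: Iodine–magnesium exchange (fast next to two ortho oxygens) then chelation-controlled 1,2-addition of the aryl Grignard reagent to the α-keto ketal, the ketone reacting before the hindered ester; the carbinol centre is set by the auxiliary, the aryl group entering on the ketone face away from the dioxolane phenyl that lies cis to the aroyl group, so the appropriate enantiomer should give R, and the S epimer is removed by chromatography.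

**Step 8**
Reactants: 13 3,5-bis(benzyloxy)phenol
Product: 14 3,5-bis(benzyloxy)-2-bromophenol
Conditions: NBS, i-Pr2NH (cat.), CH2Cl2, −78 → 0 °C
Reagents that add atoms: N-bromosuccinimide, O=C1CCC(=O)N1Br
Why: Amine-catalysed ortho-selective bromination of a phenol; the two positions ortho to OH are equivalent and are preferred over the para position, which sits between two benzyloxy groups.

**Step 9**
Reactants: 14 bromophenol
Product: 18 3,5-bis(benzyloxy)-2-(trimethylsilyl)phenyl trifluoromethanesulfonate, via aryl silyl ether 15 (not isolated), via aryllithium 16 (not isolated), via lithium silylphenoxide 17 (not isolated)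
Conditions: (Me3Si)2NH, THF, 65 °C, concentrate; n-BuLi, THF, −100 °C; Tf2O, −100 → −78 °C
Reagents that add atoms: hexamethyldisilazane, C[Si](C)(C)N[Si](C)(C)C; trifluoromethanesulfonic anhydride, O=S(=O)(OS(=O)(=O)C(F)(F)F)C(F)(F)F
Why: O-silylation, bromine–lithium exchange, 1,3-shift of silicon from oxygen to carbon (retro-Brook rearrangement) and triflation of the lithium phenoxide, the standard route to 2-silylaryl triflates as aryne precursors.

**Step 10**
Reactants: 12 tertiary carbinol ester; 18 silylaryl triflate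
Product: 22 (2R)-5,7-bis(benzyloxy)-2-[4-(benzyloxy)phenyl]-trans-4',5'-diphenyl-2-{3,5,7-tris(benzyloxy)-2-[4-(benzyloxy)phenyl]-4-oxo-4H-chromen-8-yl}spiro[chromane-3,2'-[1,3]dioxolan]-4-one, via potassium alkoxide 19 (not isolated), via 3,5-bis(benzyloxy)benzyne 20 (not isolated), via arylpotassium 21 (not isolated)
Conditions: KH, THF, 0 °C; then 18 (1.5 equiv), CsF, 18-crown-6 (cat.), THF, −20 °C → rt; aq. NH4Cl
Reagents that add atoms: none
Why: Proposed new method: alkoxide 19 attacks aryne 20 at the aryne carbon remote from the adjacent benzyloxy group (the future C8a), which leaves the carbanion of 21 next to that benzyloxy group (the future C4a), and this aryl anion attacks the methyl ester on C3 and expels methoxide, so that ring C closes through the C4–C4a bond by a 6-exo-trig acyl substitution. The closest known reaction type is the aryne annulation of salicylate esters to xanthones (O-arylation of a phenoxide by an aryne, then acylation of the aryl anion by the ortho ester), together with aryne acyl-alkylation, where 3-alkoxyarynes show the same regiochemistry; what is new is a tertiary aliphatic alkoxide as the nucleophile. No stereocentre is created: C2 (R) only uses its O–H bond and C3 is a non-stereogenic spiro ketal carbon. The step needs regioselective attack on the aryne, secured by the inductive and distortion effect of the 3-benzyloxy group, and acylation instead of protonation of the aryl anion, secured by the preformed potassium alkoxide (no O–H proton in the flask) and the six-membered transition state. It also needs the anion to spare C3, which the ketal secures while it blocks enolisation and β-elimination towards C2.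

**Step 11**
Reactants: 22 spiro ketal chromanone
Product: 24 target CNP0314633.1 [(2R,3S)-3,5,7-trihydroxy-2-(4-hydroxyphenyl)chroman-4-one whose C2 is bonded to kaempferol C8 and whose C3 is bonded to kaempferol O7 in a cis-fused dihydrofuran ring], via 3,4-dione 23 (not isolated)
Conditions: H2 (1 atm), Pd(OH)2 on carbon, EtOAc–MeOH, rt
Reagents that add atoms: none
Why: Hydrogenolysis of the seven benzyl ethers and of both benzylic C–O bonds of the diphenyldioxolane frees the C3 ketone and the kaempferol 7-OH, which closes the five-membered hemiketal on C3; because this oxygen is held by kaempferol C8 on C2, only the cis-fused hemiketal (3S) can form, so C3 is set by the untouched C2 (R).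

**Compound list**

1 | kaempferol, 3,5,7-trihydroxy-2-(4-hydroxyphenyl)-4H-chromen-4-one | O=c1c(O)c(-c2ccc(O)cc2)oc2cc(O)cc(O)c12 | starting material
2 | 3,5,7-tris(benzyloxy)-2-[4-(benzyloxy)phenyl]-4H-chromen-4-one | O=c1c(OCc2ccccc2)c(-c2ccc(OCc3ccccc3)cc2)oc2cc(OCc3ccccc3)cc(OCc3ccccc3)c12 | intermediate
3 | 3,5,7-tris(benzyloxy)-2-[4-(benzyloxy)phenyl]-8-iodo-4H-chromen-4-one | O=c1c(OCc2ccccc2)c(-c2ccc(OCc3ccccc3)cc2)oc2c(I)c(OCc3ccccc3)cc(OCc3ccccc3)c12 | intermediate
4 | 1-[4-(benzyloxy)phenyl]ethan-1-one | CC(=O)c1ccc(OCc2ccccc2)cc1 | starting material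
5 | methyl 3-[4-(benzyloxy)phenyl]-3-oxopropanoate | COC(=O)CC(=O)c1ccc(OCc2ccccc2)cc1 | intermediate
6 | methyl 3-[4-(benzyloxy)phenyl]-2-diazo-3-oxopropanoate | COC(=O)C(=[N+]=[N-])C(=O)c1ccc(OCc2ccccc2)cc1 | intermediate
7 | threo-1,2-diphenylethane-1,2-diol, threo-hydrobenzoin (one enantiomer; the SMILES omit its stereocentres throughout) | OC(c1ccccc1)C(O)c1ccccc1 | starting material
8 | methyl 3-[4-(benzyloxy)phenyl]-2-[(threo-2-hydroxy-1,2-diphenylethyl)oxy]-3-oxopropanoate (both C2 epimers) | COC(=O)C(OC(c1ccccc1)C(O)c1ccccc1)C(=O)c1ccc(OCc2ccccc2)cc1 | intermediate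
9 | methyl 3-[4-(benzyloxy)phenyl]-2-bromo-2-[(threo-2-hydroxy-1,2-diphenylethyl)oxy]-3-oxopropanoate | COC(=O)C(Br)(OC(c1ccccc1)C(O)c1ccccc1)C(=O)c1ccc(OCc2ccccc2)cc1 | intermediate
10 | methyl 2-[4-(benzyloxy)benzoyl]-trans-4,5-diphenyl-1,3-dioxolane-2-carboxylate | COC(=O)C1(C(=O)c2ccc(OCc3ccccc3)cc2)OC(c2ccccc2)C(c2ccccc2)O1 | intermediate
11 | {3,5,7-tris(benzyloxy)-2-[4-(benzyloxy)phenyl]-4-oxo-4H-chromen-8-yl}magnesium chloride | O=c1c(OCc2ccccc2)c(-c2ccc(OCc3ccccc3)cc2)oc2c([Mg]Cl)c(OCc3ccccc3)cc(OCc3ccccc3)c12 | intermediate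
12 | methyl 2-[(R)-[4-(benzyloxy)phenyl](hydroxy){3,5,7-tris(benzyloxy)-2-[4-(benzyloxy)phenyl]-4-oxo-4H-chromen-8-yl}methyl]-trans-4,5-diphenyl-1,3-dioxolane-2-carboxylate | COC(=O)C1(OC(c2ccccc2)C(c2ccccc2)O1)[C@@](O)(c1ccc(OCc2ccccc2)cc1)c1c(OCc2ccccc2)cc(OCc2ccccc2)c2c(=O)c(OCc3ccccc3)c(-c3ccc(OCc4ccccc4)cc3)oc12 | intermediate
13 | 3,5-bis(benzyloxy)phenol | Oc1cc(OCc2ccccc2)cc(OCc2ccccc2)c1 | starting material
14 | 3,5-bis(benzyloxy)-2-bromophenol | Oc1cc(OCc2ccccc2)cc(OCc2ccccc2)c1Br | intermediate
15 | [3,5-bis(benzyloxy)-2-bromophenoxy]trimethylsilane | C[Si](C)(C)Oc1cc(OCc2ccccc2)cc(OCc2ccccc2)c1Br | intermediate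
16 | {2,4-bis(benzyloxy)-6-[(trimethylsilyl)oxy]phenyl}lithium | C[Si](C)(C)Oc1cc(OCc2ccccc2)cc(OCc2ccccc2)c1[Li] | intermediate
17 | lithium 3,5-bis(benzyloxy)-2-(trimethylsilyl)phenoxide | [Li+].[O-]c1cc(OCc2ccccc2)cc(OCc2ccccc2)c1[Si](C)(C)C | intermediate
18 | 3,5-bis(benzyloxy)-2-(trimethylsilyl)phenyl trifluoromethanesulfonate | C[Si](C)(C)c1c(OS(=O)(=O)C(F)(F)F)cc(OCc2ccccc2)cc1OCc1ccccc1 | intermediate
19 | potassium alkoxide of 12 | COC(=O)C1(OC(c2ccccc2)C(c2ccccc2)O1)[C@@]([O-])(c1ccc(OCc2ccccc2)cc1)c1c(OCc2ccccc2)cc(OCc2ccccc2)c2c(=O)c(OCc3ccccc3)c(-c3ccc(OCc4ccccc4)cc3)oc12.[K+] | intermediate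
20 | 3,5-bis(benzyloxy)benzyne (1,2-didehydro-3,5-bis(benzyloxy)benzene) | C1(OCc2ccccc2)=CC(OCc2ccccc2)=CC#C1 | intermediate
21 | arylpotassium: 12 with its carbinol oxygen bonded to C1 of a 3,5-bis(benzyloxy)phenyl ring that carries potassium at C2 | COC(=O)C1(OC(c2ccccc2)C(c2ccccc2)O1)[C@@](Oc1cc(OCc2ccccc2)cc(OCc2ccccc2)c1[K])(c1ccc(OCc2ccccc2)cc1)c1c(OCc2ccccc2)cc(OCc2ccccc2)c2c(=O)c(OCc3ccccc3)c(-c3ccc(OCc4ccccc4)cc3)oc12 | intermediate
22 | (2R)-5,7-bis(benzyloxy)-2-[4-(benzyloxy)phenyl]-trans-4',5'-diphenyl-2-{3,5,7-tris(benzyloxy)-2-[4-(benzyloxy)phenyl]-4-oxo-4H-chromen-8-yl}spiro[chromane-3,2'-[1,3]dioxolan]-4-one | O=C1c2c(OCc3ccccc3)cc(OCc3ccccc3)cc2O[C@](c2ccc(OCc3ccccc3)cc2)(c2c(OCc3ccccc3)cc(OCc3ccccc3)c3c(=O)c(OCc4ccccc4)c(-c4ccc(OCc5ccccc5)cc4)oc23)C12OC(c3ccccc3)C(c3ccccc3)O2 | intermediate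
23 | (2R)-5,7-dihydroxy-2-(4-hydroxyphenyl)-2-[3,5,7-trihydroxy-2-(4-hydroxyphenyl)-4-oxo-4H-chromen-8-yl]chromane-3,4-dione | O=C1c2c(O)cc(O)cc2O[C@](c2ccc(O)cc2)(c2c(O)cc(O)c3c(=O)c(O)c(-c4ccc(O)cc4)oc23)C1=O | intermediate
24 | CNP0314633.1, (2R,3S) cis-fused hemiketal: 3,5,7-trihydroxy-2-(4-hydroxyphenyl)chroman-4-one with C2 bonded to kaempferol C8 and C3 bonded to kaempferol O7 | O=C1c2c(O)cc(O)cc2O[C@]2(c3ccc(O)cc3)c3c(cc(O)c4c(=O)c(O)c(-c5ccc(O)cc5)oc34)O[C@]12O | target

**Step count and risks**

Total steps: 11. Longest linear sequence: 7 steps (steps 3, 4, 5, 6, 7, 10, 11, from 4).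

Most likely to fail:

1. Step 10 (Proposed new method). What may go wrong: retro-aldol cleavage of the C2–C3 bond in the potassium alkoxide before it meets the aryne; protonation of the aryl anion before it reaches the ester; consumption of the aryne by the methoxide that is released. Fallback (sets out from 12, returns at 22), by known reactions in separate steps: 12 is O-arylated by aryne 20, generated from 18 with CsF in MeCN at room temperature without strong base (aryne O-arylation of an alcohol, the aryl anion being quenched by the hydroxyl proton), to give the 3,5-bis(benzyloxy)phenyl ether F1. The crowded methyl ester is cleaved at its methyl carbon with LiI in hot pyridine to the carboxylic acid F2. Trifluoroacetic anhydride in CH2Cl2 at 0 °C converts this into the mixed anhydride F3 (not isolated), which acylates the phloroglucinol-type ring ortho to the ether oxygen (both ortho positions are equivalent) in an intramolecular Friedel–Crafts acylation and so closes ring C to 22.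

2. Step 7. What may go wrong: slow 1,2-addition of the doubly ortho-substituted aryl Grignard reagent to the neopentyl-type ketone, competing attack on the ester, and poor facial selectivity. Fallback (sets out from 3 and 7, returns at 12): the two aryl groups are brought in in the opposite order. Dimethyl diazomalonate and 7 give, with Rh2(OAc)4, the hydroxy ether F4; NBS and K2CO3 brominate it to the bromomalonate F5 (not isolated), which closes to the dioxolane diester F6, whose two ester groups are homotopic. Grignard reagent 11, made from 3 as in step 7, should add once to this diester at −78 °C (chelated tetrahedral intermediate) to give the keto ester F7. Commercial 4-(benzyloxy)phenylmagnesium bromide, a small nucleophile that can be used in excess, then adds to the ketone to give 12 and its C2 epimer, separated as before. Because the two aryl groups have changed roles, the same face preference now leads to the opposite C2 configuration, so the enantiomer of 7 is chosen anew to deliver R at C2.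

3. Step 11. What may go wrong: slow hydrogenolysis of the crowded diphenyldioxolane, and reductive cleavage of the doubly benzylic C2–O1 bond competing with debenzylation. Fallback (sets out from 22, ends at 24): non-reductive dealkylation with BCl3 and pentamethylbenzene as cation scavenger in CH2Cl2 at −78 °C. This should cleave the seven aryl benzyl ethers and open the dioxolane at a benzylic C–O bond; aqueous work-up then collapses the remaining hemiketal ether to the C3 ketone, which closes with kaempferol O7 to 24 without an isolated intermediate.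

**Further compounds**

F1 | step 10 | methyl 2-[(R)-[3,5-bis(benzyloxy)phenoxy][4-(benzyloxy)phenyl]{3,5,7-tris(benzyloxy)-2-[4-(benzyloxy)phenyl]-4-oxo-4H-chromen-8-yl}methyl]-trans-4,5-diphenyl-1,3-dioxolane-2-carboxylate | COC(=O)C1(OC(c2ccccc2)C(c2ccccc2)O1)[C@@](Oc1cc(OCc2ccccc2)cc(OCc2ccccc2)c1)(c1ccc(OCc2ccccc2)cc1)c1c(OCc2ccccc2)cc(OCc2ccccc2)c2c(=O)c(OCc3ccccc3)c(-c3ccc(OCc4ccccc4)cc3)oc12
F2 | step 10 | 2-[(R)-[3,5-bis(benzyloxy)phenoxy][4-(benzyloxy)phenyl]{3,5,7-tris(benzyloxy)-2-[4-(benzyloxy)phenyl]-4-oxo-4H-chromen-8-yl}methyl]-trans-4,5-diphenyl-1,3-dioxolane-2-carboxylic acid | OC(=O)C1(OC(c2ccccc2)C(c2ccccc2)O1)[C@@](Oc1cc(OCc2ccccc2)cc(OCc2ccccc2)c1)(c1ccc(OCc2ccccc2)cc1)c1c(OCc2ccccc2)cc(OCc2ccccc2)c2c(=O)c(OCc3ccccc3)c(-c3ccc(OCc4ccccc4)cc3)oc12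
F3 | step 10 | mixed anhydride of F2 with trifluoroacetic acid | O=C(OC(=O)C(F)(F)F)C1(OC(c2ccccc2)C(c2ccccc2)O1)[C@@](Oc1cc(OCc2ccccc2)cc(OCc2ccccc2)c1)(c1ccc(OCc2ccccc2)cc1)c1c(OCc2ccccc2)cc(OCc2ccccc2)c2c(=O)c(OCc3ccccc3)c(-c3ccc(OCc4ccccc4)cc3)oc12
F4 | step 7 | dimethyl 2-[(threo-2-hydroxy-1,2-diphenylethyl)oxy]propanedioate | COC(=O)C(OC(c1ccccc1)C(O)c1ccccc1)C(=O)OC
F5 | step 7 | dimethyl 2-bromo-2-[(threo-2-hydroxy-1,2-diphenylethyl)oxy]propanedioate | COC(=O)C(Br)(OC(c1ccccc1)C(O)c1ccccc1)C(=O)OC
F6 | step 7 | dimethyl trans-4,5-diphenyl-1,3-dioxolane-2,2-dicarboxylate | COC(=O)C1(C(=O)OC)OC(c2ccccc2)C(c2ccccc2)O1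
F7 | step 7 | methyl trans-4,5-diphenyl-2-{3,5,7-tris(benzyloxy)-2-[4-(benzyloxy)phenyl]-4-oxo-4H-chromene-8-carbonyl}-1,3-dioxolane-2-carboxylate | COC(=O)C1(C(=O)c2c(OCc3ccccc3)cc(OCc3ccccc3)c3c(=O)c(OCc4ccccc4)c(-c4ccc(OCc5ccccc5)cc4)oc23)OC(c2ccccc2)C(c2ccccc2)O1
F0 | step 11 | none | none
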